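The route rests on cutting the O1–C8a bond of ring C. The feature exploited is that O5 and O8 sit para on ring A, so ring A can be oxidised to a p-quinone in which the hydrogen-bearing C8a is the conjugate-acceptor carbon of both the C5 carbonyl and the C4 ketone. Treating an open-chain alpha-formyl deoxybenzoin (free phenol at the future C8, methyl ether at C5, benzyl ether at C7, enolised formyl group) with PhI(OAc)2 in wet acetonitrile should unmask this quinone, let the enol oxygen add to C8a and, after tautomerisation, give the 5,8-dihydroxyisoflavone in one operation. Selective 8-O-methylation, debenzylation and a Claisen shift of a 7-O-(1,1-dimethylallyl) group to C6 complete the target.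

Key step: step 8

Remark: compound 11 is drawn as the keto aldehyde but should exist and react as its hydrogen-bonded (Z)-hydroxymethylene enol, so its alpha carbon needs no stereocontrol; positions from step 8 on are given in chromone numbering (O1 to C8a).

Step 1
Reactants: 1 2-hydroxy-4-methoxybenzaldehyde
Product: 2 2-(benzyloxy)-4-methoxybenzaldehyde
Conditions: BnBr (1.1 equiv), K2CO3 (1.5 equiv), DMF, 60 °C
Reagents that add atoms: benzyl bromide, BrCc1ccccc1
Why: Williamson ether synthesis, in which the phenoxide is the only nucleophile present and benzyl bromide is an unhindered SN2 electrophile, the aldehyde being untouched.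

Step 2
Reactants: 2 2-(benzyloxy)-4-methoxybenzaldehyde
Product: 4 2-(benzyloxy)-4-methoxyphenol, via aryl formate 3 (not isolated)
Conditions: mCPBA (1.3 equiv), CH2Cl2, 0 °C to rt; aq. NaHCO3 wash; then K2CO3 (cat.), MeOH, rt
Reagents that add atoms: mCPBA, OOC(=O)c1cccc(Cl)c1
Why: Baeyer–Villiger (Dakin-type) oxidation, in which the electron-rich 2,4-dialkoxyphenyl group migrates in preference to hydride to give formate 3, and methanolysis frees the phenol only after the peracid has been washed out.

Step 3
Reactants: 4 2-(benzyloxy)-4-methoxyphenol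
Product: 5 2-(benzyloxy)-4-methoxyphenyl acetate
Conditions: Ac2O (1.5 equiv), pyridine, DMAP (cat.), CH2Cl2, rt
Reagents that add atoms: acetic anhydride, CC(=O)OC(C)=O
Why: DMAP-catalysed O-acetylation of a phenol, which turns the strongest donor on the ring into a weak one so that it no longer directs the coming acylation.

Step 4
Reactants: 6 2-(2,4,5-trimethoxyphenyl)acetic acid
Product: 7 2-(2,4,5-trimethoxyphenyl)acetyl chloride (used crude)
Conditions: (COCl)2 (1.3 equiv), DMF (cat.), CH2Cl2, 0 °C to rt
Reagents that add atoms: oxalyl chloride, O=C(Cl)C(=O)Cl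
Why: Acid chloride formation through the Vilsmeier-type chloroiminium salt from (COCl)2 and DMF, which works without heating or Lewis acid and is tolerated by the trimethoxyarene.

Step 5
Reactants: 5 2-(benzyloxy)-4-methoxyphenyl acetate; 7 2-(2,4,5-trimethoxyphenyl)acetyl chloride
Product: 8 2-(benzyloxy)-4-methoxy-5-[2-(2,4,5-trimethoxyphenyl)acetyl]phenyl acetate
Conditions: SnCl4 (1.5 equiv), CH2Cl2, −10 to 0 °C; aq. HCl work-up
Reagents that add atoms: none
Why: Friedel–Crafts acylation at C5 of the phenyl acetate, the one unhindered carbon that is ortho to the methoxy and para to the benzyloxy group (C3 is flanked by two ethers, C6 is activated only by the weakly donating acetoxy group), with SnCl4 at low temperature mild enough to spare the benzyl ether and the acetate.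

Step 6
Reactants: 8 2-(benzyloxy)-4-methoxy-5-[2-(2,4,5-trimethoxyphenyl)acetyl]phenyl acetate
Product: 9 1-[4-(benzyloxy)-5-hydroxy-2-methoxyphenyl]-2-(2,4,5-trimethoxyphenyl)ethan-1-one
Conditions: K2CO3 (0.3 equiv), degassed MeOH, rt, N2; dilute HCl work-up
Reagents that add atoms: none
Why: Base-catalysed transesterification (methanolysis) of an aryl acetate, far faster than any reaction of the ketone or the ethers, with air excluded to protect the deoxybenzoin enolate.

Step 7
Reactants: 9 1-[4-(benzyloxy)-5-hydroxy-2-methoxyphenyl]-2-(2,4,5-trimethoxyphenyl)ethan-1-one; 10 ethyl formate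
Product: 11 3-[4-(benzyloxy)-5-hydroxy-2-methoxyphenyl]-3-oxo-2-(2,4,5-trimethoxyphenyl)propanal (enol form in solution)
Conditions: NaH (4 equiv), HCO2Et (10 equiv), THF, 0 °C to rt; then cold 1 M HCl
Reagents that add atoms: none
Why: Crossed Claisen condensation (C-formylation) of the ketone enolate with the non-enolisable formate, driven by formation of the stabilised product enolate, with the phenoxide as spectator and the ortho methoxy group preventing any pyranone closure at this stage.

Step 8
Reactants: 11 3-[4-(benzyloxy)-5-hydroxy-2-methoxyphenyl]-3-oxo-2-(2,4,5-trimethoxyphenyl)propanal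
Product: 13 7-(benzyloxy)-5,8-dihydroxy-3-(2,4,5-trimethoxyphenyl)-4H-chromen-4-one, via acylquinone 12 (not isolated)
Conditions: PhI(OAc)2 (1.05 equiv), MeCN/H2O 3:1, 0 °C to rt, Ar
Reagents that add atoms: water, O
Why: Proposed new method: ligand exchange of the free phenol on trivalent iodine, attack of water at the para carbon that carries the methoxy group and loss of methanol should give acylquinone 12, whose enol oxygen then adds to C8a in an intramolecular oxa-Michael addition; tautomerisation of the adduct to the aromatic hydroquinone 13 makes the sequence a net dehydrogenative C–O coupling. The closest known reaction types are the oxidative closure of 2-hydroxybenzophenones to xanthones through a quinone and the addition of nucleophiles at C3 of 2-acyl-1,4-benzoquinones, while the oxidation itself is the standard PhI(OAc)2 conversion of 4-methoxyphenols into 1,4-benzoquinones. Ring C closes in a 6-endo-trig mode onto the C4a=C8a double bond, and no stereocentre is formed. Chemoselective oxidation of ring A is needed and is secured because only ring A carries a free hydroxyl (ring B is fully methylated) and because one equivalent of oxidant is used with no added acid. Attack by oxygen rather than carbon at C8a is also needed: the chelated enol geometry places the enol oxygen six atoms from C8a, this carbon is activated by both the C5 and C4 carbonyls, and the acidic enol is a better nucleophile than ring B in neutral aqueous medium. The usual closure through the C5 oxygen is excluded because that oxygen is a methyl ether before oxidation and a quinone carbonyl after it.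

Step 9
Reactants: 13 7-(benzyloxy)-5,8-dihydroxy-3-(2,4,5-trimethoxyphenyl)-4H-chromen-4-one
Product: 14 7-(benzyloxy)-5-hydroxy-8-methoxy-3-(2,4,5-trimethoxyphenyl)-4H-chromen-4-one
Conditions: MeI (1.1 equiv), K2CO3 (1.2 equiv), degassed acetone, rt to 40 °C, Ar
Reagents that add atoms: iodomethane, CI
Why: Williamson methylation in which the 5-hydroxyl, hydrogen-bonded to the C4 carbonyl, is far less nucleophilic than the free 8-phenoxide, so one equivalent of MeI should alkylate O8 only, air being excluded because the hydroquinone is oxidisable in base.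

Step 10
Reactants: 14 7-(benzyloxy)-5-hydroxy-8-methoxy-3-(2,4,5-trimethoxyphenyl)-4H-chromen-4-one
Product: 15 5,7-dihydroxy-8-methoxy-3-(2,4,5-trimethoxyphenyl)-4H-chromen-4-one (isocaviunin)
Conditions: H2 (1 atm), Pd/C (10 wt % Pd on carbon), EtOAc/MeOH, rt
Reagents that add atoms: none
Why: Catalytic hydrogenolysis of the benzylic C–O bond, which at 1 atm and room temperature is much faster than reduction of the chromone C2=C3 bond and leaves the aryl methyl ethers alone.

Step 11
Reactants: 16 2-methylbut-3-en-2-ol
Product: 17 tert-butyl 2-methylbut-3-en-2-yl carbonate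
Conditions: n-BuLi (1.0 equiv), THF, −78 °C; Boc2O (1.05 equiv), −78 °C to rt; aq. NH4Cl
Reagents that add atoms: di-tert-butyl dicarbonate, CC(C)(C)OC(=O)OC(=O)OC(C)(C)C
Why: Acylation of a lithium alkoxide with Boc2O (mixed carbonate formation), the standard preparation of tertiary allylic tert-butyl carbonates.

Step 12
Reactants: 15 5,7-dihydroxy-8-methoxy-3-(2,4,5-trimethoxyphenyl)-4H-chromen-4-one; 17 tert-butyl 2-methylbut-3-en-2-yl carbonate
Product: 18 5-hydroxy-8-methoxy-7-[(2-methylbut-3-en-2-yl)oxy]-3-(2,4,5-trimethoxyphenyl)-4H-chromen-4-one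
Conditions: 17 (1.5 equiv), Pd(PPh3)4 (5 mol %), 4 Å sieves, THF, 0 °C to rt
Reagents that add atoms: none
Why: Decarboxylative Tsuji–Trost allylic etherification, in which ionisation of 17 releases CO2 and tert-butoxide, the base deprotonates the acidic free 7-hydroxyl, and the phenoxide attacks the 1,1-dimethylallyl palladium cation at its more substituted end under kinetic control at low temperature, the chelated 5-hydroxyl staying out.

Step 13
Reactants: 18 5-hydroxy-8-methoxy-7-[(2-methylbut-3-en-2-yl)oxy]-3-(2,4,5-trimethoxyphenyl)-4H-chromen-4-one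
Product: 20 5,7-dihydroxy-8-methoxy-6-(3-methylbut-2-en-1-yl)-3-(2,4,5-trimethoxyphenyl)-4H-chromen-4-one (6-prenylisocaviunin), via dienone 19 (not isolated)
Conditions: PhNEt2, 120 °C, Ar
Reagents that add atoms: none
Why: Aromatic Claisen rearrangement, whose [3,3] shift can end productively only at C6, the single hydrogen-bearing ortho position (a shift to the methoxy-bearing C8 is reversible), the allylic inversion turning the 1,1-dimethylallyl group into prenyl and enolisation of dienone 19 restoring the 7-hydroxyl.

Compound list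
1 | 2-hydroxy-4-methoxybenzaldehyde | COc1ccc(C=O)c(O)c1 | starting material
2 | 2-(benzyloxy)-4-methoxybenzaldehyde | COc1ccc(C=O)c(OCc2ccccc2)c1 | intermediate
3 | 2-(benzyloxy)-4-methoxyphenyl formate | COc1ccc(OC=O)c(OCc2ccccc2)c1 | intermediate (not isolated)
4 | 2-(benzyloxy)-4-methoxyphenol | COc1ccc(O)c(OCc2ccccc2)c1 | intermediate
5 | 2-(benzyloxy)-4-methoxyphenyl acetate | COc1ccc(OC(C)=O)c(OCc2ccccc2)c1 | intermediate
6 | 2-(2,4,5-trimethoxyphenyl)acetic acid | COc1cc(OC)c(CC(=O)O)cc1OC | starting material
7 | 2-(2,4,5-trimethoxyphenyl)acetyl chloride | COc1cc(OC)c(CC(=O)Cl)cc1OC | intermediate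
8 | 2-(benzyloxy)-4-methoxy-5-[2-(2,4,5-trimethoxyphenyl)acetyl]phenyl acetate | COc1cc(OC)c(CC(=O)c2cc(OC(C)=O)c(OCc3ccccc3)cc2OC)cc1OC | intermediate
9 | 1-[4-(benzyloxy)-5-hydroxy-2-methoxyphenyl]-2-(2,4,5-trimethoxyphenyl)ethan-1-one | COc1cc(OC)c(CC(=O)c2cc(O)c(OCc3ccccc3)cc2OC)cc1OC | intermediate
10 | ethyl formate | CCOC=O | starting material
11 | 3-[4-(benzyloxy)-5-hydroxy-2-methoxyphenyl]-3-oxo-2-(2,4,5-trimethoxyphenyl)propanal (enolised, no fixed stereocentre) | COc1cc(OC)c(C(C=O)C(=O)c2cc(O)c(OCc3ccccc3)cc2OC)cc1OC | intermediate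
12 | 3-[4-(benzyloxy)-3,6-dioxocyclohexa-1,4-dien-1-yl]-3-oxo-2-(2,4,5-trimethoxyphenyl)propanal | COc1cc(OC)c(C(C=O)C(=O)C2=CC(=O)C(OCc3ccccc3)=CC2=O)cc1OC | intermediate (not isolated)
13 | 7-(benzyloxy)-5,8-dihydroxy-3-(2,4,5-trimethoxyphenyl)-4H-chromen-4-one | COc1cc(OC)c(-c2coc3c(O)c(OCc4ccccc4)cc(O)c3c2=O)cc1OC | intermediate
14 | 7-(benzyloxy)-5-hydroxy-8-methoxy-3-(2,4,5-trimethoxyphenyl)-4H-chromen-4-one | COc1cc(OC)c(-c2coc3c(OC)c(OCc4ccccc4)cc(O)c3c2=O)cc1OC | intermediate
15 | 5,7-dihydroxy-8-methoxy-3-(2,4,5-trimethoxyphenyl)-4H-chromen-4-one (isocaviunin) | COc1cc(OC)c(-c2coc3c(OC)c(O)cc(O)c3c2=O)cc1OC | intermediate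
16 | 2-methylbut-3-en-2-ol | CC(C)(O)C=C | starting material
17 | tert-butyl 2-methylbut-3-en-2-yl carbonate | CC(C)(C)OC(=O)OC(C)(C)C=C | intermediate
18 | 5-hydroxy-8-methoxy-7-[(2-methylbut-3-en-2-yl)oxy]-3-(2,4,5-trimethoxyphenyl)-4H-chromen-4-one | COc1cc(OC)c(-c2coc3c(OC)c(OC(C)(C)C=C)cc(O)c3c2=O)cc1OC | intermediate
19 | 5-hydroxy-8-methoxy-6-(3-methylbut-2-en-1-yl)-3-(2,4,5-trimethoxyphenyl)-4H-chromene-4,7(6H)-dione (racemic at C6, transient) | COc1cc(OC)c(C2=COC3=C(OC)C(=O)C(CC=C(C)C)C(O)=C3C2=O)cc1OC | intermediate (not isolated)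
20 | 5,7-dihydroxy-8-methoxy-6-(3-methylbut-2-en-1-yl)-3-(2,4,5-trimethoxyphenyl)-4H-chromen-4-one (6-prenylisocaviunin) | COc1cc(OC)c(-c2coc3c(OC)c(O)c(CC=C(C)C)c(O)c3c2=O)cc1OC | target

Total step count: 13.
Longest linear sequence: 11 steps (steps 1, 2, 3, 5, 6, 7, 8, 9, 10, 12, 13, from 1 to 20). Steps 4 and 11 are side branches.

Steps most likely to fail

Step 8 (Proposed new method). The trivalent iodine reagent may attack the enol carbon or the electron-rich ring B instead of the phenol. The quinone may be intercepted by water or by carbon attack from ring B before the enol oxygen closes. The hydroquinone may also be oxidised further by residual oxidant, which a dithionite wash after complete cyclisation should reverse. The fallback uses known chemistry only, sets out from 6 and comes back at 13. Friedel–Crafts (Nencki-type) acylation of phloroglucinol with acid 6 in BF3·OEt2 at 80 °C should give 2-(2,4,5-trimethoxyphenyl)-1-(2,4,6-trihydroxyphenyl)ethan-1-one F1. DMF/BF3·OEt2/MsCl should then insert C2 and close ring C in the ordinary way through an ortho hydroxyl, giving 5,7-dihydroxy-3-(2,4,5-trimethoxyphenyl)-4H-chromen-4-one F2. BnBr/K2CO3 in acetone should benzylate only the unchelated 7-hydroxyl, giving 7-(benzyloxy)-5-hydroxy-3-(2,4,5-trimethoxyphenyl)-4H-chromen-4-one F3. Elbs persulfate oxidation (K2S2O8, aqueous KOH/pyridine) hydroxylates para to the 5-phenoxide, that is at C8, and should give potassium 7-(benzyloxy)-5-hydroxy-4-oxo-3-(2,4,5-trimethoxyphenyl)-4H-chromen-8-yl sulfate F4. Dilute HCl should hydrolyse F4 to 13. This sequence is regiochemically reliable, though the persulfate step is typically modest in efficiency.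

Step 5. The electron-rich arylacetyl cation may lose CO to a stabilised benzyl cation, so that alkylation replaces acylation. The acid chloride may also acylate its own trimethoxyphenyl ring, or the Lewis acid may cleave the benzyl ether. The fallback sets out from 5 and comes back at 8. Acetylation of 5 with acetyl chloride/SnCl4 at −20 °C, at the same ring carbon and with a small acylium ion that cannot lose CO, should give 5-acetyl-2-(benzyloxy)-4-methoxyphenyl acetate F5. Palladium-catalysed ketone alpha-arylation of F5 with 1-bromo-2,4,5-trimethoxybenzene (Pd2(dba)3, Xantphos, K3PO4, toluene, 80 °C) should then attach ring B to the methyl carbon and give 8. Any loss of the acetate under the basic conditions is harmless, since it gives 9, the product of the next step.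

Step 12. The phenoxide may attack the unsubstituted end of the allyl palladium intermediate, giving the linear prenyl ether, which cannot deliver a prenyl group to C6. The 7-hydroxyl next to the 8-methoxy group may also react sluggishly. The fallback sets out from 15 and comes back at 18. Copper-catalysed propargylic etherification with 3-chloro-3-methylbut-1-yne (CuCl2 cat., DBU, MeCN, 0 °C) should give 5-hydroxy-8-methoxy-7-[(2-methylbut-3-yn-2-yl)oxy]-3-(2,4,5-trimethoxyphenyl)-4H-chromen-4-one F6. Semi-hydrogenation of F6 over Lindlar catalyst (Pd on CaCO3 poisoned with Pb(OAc)2, quinoline, H2 1 atm, EtOAc) should give 18.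

Further compounds
F1 | step 8 | 2-(2,4,5-trimethoxyphenyl)-1-(2,4,6-trihydroxyphenyl)ethan-1-one | COc1cc(OC)c(CC(=O)c2c(O)cc(O)cc2O)cc1OC
F2 | step 8 | 5,7-dihydroxy-3-(2,4,5-trimethoxyphenyl)-4H-chromen-4-one | COc1cc(OC)c(-c2coc3cc(O)cc(O)c3c2=O)cc1OC
F3 | step 8 | 7-(benzyloxy)-5-hydroxy-3-(2,4,5-trimethoxyphenyl)-4H-chromen-4-one | COc1cc(OC)c(-c2coc3cc(OCc4ccccc4)cc(O)c3c2=O)cc1OC
F4 | step 8 | potassium 7-(benzyloxy)-5-hydroxy-4-oxo-3-(2,4,5-trimethoxyphenyl)-4H-chromen-8-yl sulfate | COc1cc(OC)c(-c2coc3c(OS(=O)(=O)[O-])c(OCc4ccccc4)cc(O)c3c2=O)cc1OC.[K+]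
F5 | step 5 | 5-acetyl-2-(benzyloxy)-4-methoxyphenyl acetate | CC(=O)Oc1cc(C(C)=O)c(OC)cc1OCc1ccccc1
F6 | step 12 | 5-hydroxy-8-methoxy-7-[(2-methylbut-3-yn-2-yl)oxy]-3-(2,4,5-trimethoxyphenyl)-4H-chromen-4-one | COc1cc(OC)c(-c2coc3c(OC)c(OC(C)(C)C#C)cc(O)c3c2=O)cc1OC
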